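The partner is the limiting reagent of this flask: taken one to one, its charge covers 95.0% of the substrate, and that share is the flask's roof.

all flasks: substrate 0.050 M; free catalyst 0.50 mM

| charge | partner | remark | time |
|---|---|---|---|
| delta | 0.024 M (fed, over 30 h) | run made earlier |  |
| eta | 0.036 M (fed, over 30 h) | run made earlier |  |
| flask | 0.0475 M (fed, over 30 h) |  | 5.0 d |

- delta (time / d: product / %, substrate / %): 0.833: 8.8, 90.5; 1.67: 24.0, 73.2; 2.50: 34.2, 62.6; 3.00: 40.5, 59.4; 4.00: 44.4, 54.4
- eta (time / d: product / %, substrate / %): 0.333: 2.2, 96.6; 1.04: 15.4, 82.9; 1.67: 27.0, 69.3; 3.00: 54.1, 45.5; 4.00: 65.6, 36.5

(readings scatter by 1 percentage point)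

- why nothing more happens at 5.0 d, or that something still does (the partner has run out first / all of the substrate has reacted / it is still moving / forward and back rates have come level / no working catalyst is left)
- product at 5.0 d, in percent of the substrate charged

- the reaction counts as stopped when no species that holds the substrate changes by six tenths of a point or more over the second half of the time

In eta, the dose ended at 1.25 d and substrate fell from 69.3% to 45.5% between 1.67 d and 3.00 d. Yet product gained 0.204 d⁻¹ of the charge then and 0.184 d⁻¹ before, a gap that readings scattering by 1 percentage point cannot tell from none.

Following one catalyst molecule clears this up. In eta it passes its cycle 20.4 d⁻¹ on average over that stretch, and the readings do not show that count following substrate down, so this reckoning takes the stretch as near zero-order in substrate and carries its pace on.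

Days to the roof, the roof over the pace: 95.0% / 0.204 d⁻¹ = 4.66 d

The same reckoning gives delta 2.36 d and eta 3.53 d. Delta, 0.144 d past its time, read 14 points under its roof. Eta, 0.466 d past, read 6.4 points under. The flask at 5.0 d stands 0.340 d past, so this reckoning puts its product between 81.0% and 88.6%. Full pace gives about 51.0% at half time, so the second half gains about 30 points, which the stopping rule does not allow.

The forecast says it is still moving, “so it is still moving”, with 83%.

The flask gives it is still moving and 85.2%.

    partner + free catalyst → catalyst intermediate A (k = 2.20 M⁻¹ min⁻¹)
    substrate + catalyst intermediate A → catalyst intermediate B (k = 2.40 M⁻¹ min⁻¹)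
    catalyst intermediate B ⇌ catalyst intermediate C (K = 1.10, k = 0.0300 min⁻¹)
    catalyst intermediate C → free catalyst + product (k = 1.10 min⁻¹)

The neighbouring flask holds 0.030 M of substrate, so partner stands at 1.58 equiv and substrate becomes the limiting reagent, with the whole charge as roof. The same amount of product per day is a larger share of this smaller charge:

Days to the roof in the neighbouring flask: 2.94 d

That is 2.06 d short of 5.0 d. The neighbouring flask gives 98.8%, with 1.1% of its substrate left unbound.

The data were computed from invented constants; noise was put on by code.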